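**Plan**
- Retrosynthetic cuts, in order: the acetyl–O bond at C7; C11–H (from a C11 peroxy-hemiketal); the two C–O bonds of the 1,2-dioxane ring (back to H2O2, a 7,8-epoxide and a C11 ketone); C8–CH3 (from C8–I and C8–SiMe3); C8–C9 (closure of the fourteen-membered carbocycle); C1–C2 together with the lactone C–O bond (fragment union).
- Enabling feature: in the 1,2-dioxane ring the peroxide carbons C8 (quaternary, CH3) and C11 sit 1,4 across C9–C10. Without the O–O bridge, C11 is a ketone and the anti C7–O/C8–O pair is a 7E-alkene, so C8–C9 is the allylic bond of a γ,δ-unsaturated ketone: the ene adduct of a C7≡C8 alkyne and a C9=C10–C11(OH) allylic alcohol.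
- Forward order: fragment A (enal 7) and fragment B (allylic bromide 19) give the cis-α-methylene-γ-butyrolactone 22; ruthenium-catalysed alkyne–allyl alcohol coupling closes the fourteen-membered carbocycle at C8–C9; transannular epoxide perhydrolysis, reduction and acetylation build the 1,2-dioxane.
- Stereochemistry: C1/C2 from a catalytic asymmetric syn-allylation; C7/C8 from Shi epoxidation of the 7E-alkene (geometry set by the cis H/C addition of the key step) and invertive opening at C8; C11 from hydride delivery anti to the macrocyclic bridge; 3E from carboalumination; 12Z from a six-membered lactone ring.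

Key step: step 12

Remark on numbering: cembrane numbering is used. C1 is the lactone β-CH, C2 the lactone CH–O, C3=C4(CH3), C5, C6, C7 (OAc), C8 (CH3, O–O), C9, C10, C11 (O–O), C12(CH3)=C13, C14; the lactone carbons are C15 (α), C16 (C=O) and C17 (=CH2).
Remark on the chemistry: the C11 carbinol centre of 13–22 is carried as an epimer mixture because step 12 converts it into a ketone; the C1 carbinol of 18 is likewise lost in step 10.

Step 1
Reactants: 1 hexa-1,5-diyne
Product: 3 trimethyl(hexa-1,5-diyn-1-yl)silane, via lithium acetylide 2 (not isolated)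
Conditions: n-BuLi (1.0 equiv), THF, −78 °C; TMSCl
Reagents that add atoms: chlorotrimethylsilane, C[Si](C)(C)Cl
Why: Monodeprotonation of the symmetrical diyne and C-silylation of the acetylide should give the mono-silyl diyne, separable from recovered diyne and bis-silylated material; the silyl group later directs the ruthenium coupling.

Step 2
Reactants: 3 trimethyl(hexa-1,5-diyn-1-yl)silane
Product: 6 (2E)-3-methyl-7-(trimethylsilyl)hept-2-en-6-yn-1-ol, via alkenylalane 4 (not isolated), via lithium alanate 5 (not isolated)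
Conditions: Me3Al, Cp2ZrCl2 (20 mol%), CH2Cl2, 0 °C → rt; n-BuLi, THF, −78 °C; (CH2O)n, → rt
Reagents that add atoms: trimethylaluminium, C[Al](C)C; formaldehyde (as paraformaldehyde), C=O
Why: Zirconium-catalysed methylalumination (Negishi carboalumination) adds CH3 and Al cis across the free terminal alkyne only, and hydroxymethylation of the alanate with retention fixes the 3E geometry.

Step 3
Reactants: 6 (2E)-3-methyl-7-(trimethylsilyl)hept-2-en-6-yn-1-ol
Product: 7 (2E)-3-methyl-7-(trimethylsilyl)hept-2-en-6-ynal (fragment A)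
Conditions: MnO2, CH2Cl2, rt
Reagents that add atoms: none
Why: Allylic oxidation with MnO2 should give the enal without touching the silylalkyne or the alkene geometry.

Step 4
Reactants: 8 but-3-en-1-ol; 9 methacryloyl chloride
Product: 10 but-3-en-1-yl 2-methylprop-2-enoate
Conditions: Et3N, DMAP (cat.), CH2Cl2, 0 °C
Reagents that add atoms: none
Why: Standard O-acylation of a primary alcohol by an acid chloride.

Step 5
Reactants: 10 but-3-en-1-yl 2-methylprop-2-enoate
Product: 11 3-methyl-5,6-dihydro-2H-pyran-2-one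
Conditions: second-generation Grubbs catalyst (2 mol%), CH2Cl2, 40 °C, 0.01 M
Reagents that add atoms: none
Why: Ring-closing metathesis forms the six-membered unsaturated lactone, whose ring forces the carbons that become C11 and C14 to be cis on the future 12,13-alkene.

Step 6
Reactants: 11 3-methyl-5,6-dihydro-2H-pyran-2-one
Product: 13 (3Z)-4-methylhepta-3,6-diene-1,5-diol, via lactol 12 (not isolated)
Conditions: iBu2AlH (1.05 equiv), CH2Cl2, −78 °C; CH2=CHMgBr (3 equiv), THF, −78 → 0 °C
Reagents that add atoms: vinylmagnesium bromide, C=C[Mg]Br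
Why: Partial reduction to the lactol and 1,2-addition of the vinyl Grignard reagent to its ring-opened Z-enal form should give the diol with the Z-alkene intact.

Step 7
Reactants: 13 (3Z)-4-methylhepta-3,6-diene-1,5-diol
Product: 14 (3Z)-4-methyl-1,5-bis(triethylsilyloxy)hepta-3,6-diene
Conditions: TESCl (2.4 equiv), imidazole, CH2Cl2, 0 °C
Reagents that add atoms: chlorotriethylsilane, CC[Si](Cl)(CC)CC
Why: Exhaustive silylation of both hydroxyl groups.

Step 8
Reactants: 14 (3Z)-4-methyl-1,5-bis(triethylsilyloxy)hepta-3,6-diene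
Product: 15 (3Z)-4-methyl-5-(triethylsilyloxy)hepta-3,6-dienal
Conditions: (COCl)2, DMSO, CH2Cl2, −78 → −40 °C; iPr2NEt, −78 °C
Reagents that add atoms: none
Why: Under Swern conditions a primary triethylsilyl ether is cleaved and oxidised in preference to a secondary one, which should deliver the β,γ-unsaturated aldehyde at low temperature without conjugation.

Step 9
Reactants: 15 (3Z)-4-methyl-5-(triethylsilyloxy)hepta-3,6-dienal; 16 methyl prop-2-ynoate
Product: 18 methyl (5Z)-3-hydroxy-6-methyl-2-methylidene-7-(triethylsilyloxy)nona-5,8-dienoate, via aluminoacrylate 17 (not isolated)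
Conditions: 16, iBu2AlH, N-methylmorpholine N-oxide, THF, 0 °C; then 15, 0 °C → rt
Reagents that add atoms: none
Why: 1,4-Hydroalumination of the propiolate gives the α-aluminoacrylate, which adds to the aldehyde under neutral conditions (vinylalumination) to give the Morita–Baylis–Hillman-type adduct without the amine base that would conjugate the β,γ-unsaturated aldehyde.

Step 10
Reactants: 18 methyl (5Z)-3-hydroxy-6-methyl-2-methylidene-7-(triethylsilyloxy)nona-5,8-dienoate
Product: 19 methyl (2Z,5Z)-2-(bromomethyl)-6-methyl-7-(triethylsilyloxy)nona-2,5,8-trienoate (fragment B)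
Conditions: NBS, Me2S, CH2Cl2, −40 → 0 °C
Reagents that add atoms: N-bromosuccinimide, O=C1CCC(=O)N1Br
Why: SN2′ bromination of the Morita–Baylis–Hillman alcohol with the Corey–Kim reagent should give the thermodynamically preferred 2Z-2-(bromomethyl)enoate and leave the silyl ether intact.

Step 11
Reactants: 7 (2E)-3-methyl-7-(trimethylsilyl)hept-2-en-6-ynal; 19 methyl (2Z,5Z)-2-(bromomethyl)-6-methyl-7-(triethylsilyloxy)nona-2,5,8-trienoate
Product: 22 (4S,5S)-4-[(2Z)-4-hydroxy-3-methylhexa-2,5-dien-1-yl]-3-methylidene-5-[(1E)-2-methyl-6-(trimethylsilyl)hex-1-en-5-yn-1-yl]oxolan-2-one, via silyl ether 20 (not isolated), via hydroxy ester 21 (not isolated)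
Conditions: CrCl2 (10 mol%), chiral carbazole-bis(oxazoline) ligand (enantiomer that directs Re-face addition), Mn powder, TMSCl, iPr2NEt (cat.), THF, rt; then PPTS, MeOH, rt
Reagents that add atoms: none
Why: In this chromium-catalysed asymmetric Nozaki–Hiyama-type 2-(alkoxycarbonyl)allylation the γ-substituted allylchromium should add through a chair transition state to the Re face of the enal (ligand control) to give the syn adduct with C1 (S) and C2 (S), and mild acid then removes both silyl ethers and closes the cis-fused α-methylene-γ-butyrolactone.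

Step 12
Reactants: 22 (4S,5S)-4-[(2Z)-4-hydroxy-3-methylhexa-2,5-dien-1-yl]-3-methylidene-5-[(1E)-2-methyl-6-(trimethylsilyl)hex-1-en-5-yn-1-yl]oxolan-2-one
Product: 24 (1S,2S,3E,7Z,12Z)-11-oxo-8-(trimethylsilyl)-19-norcembra-3,7,12,15(17)-tetraen-16,2-olide, via dienol 23 (not isolated)
Conditions: [CpRu(MeCN)3]PF6 (10 mol%), acetone, 0.002 M (slow addition), rt
Reagents that add atoms: none
Why: The cationic cyclopentadienylruthenium centre binds the silylalkyne (C7≡C8) and the monosubstituted alkene (C9=C10), oxidative cyclisation gives a ruthenacyclopentene with the new C8–C9 bond at the silicon-bearing carbon, and β-hydride elimination of the carbinol hydrogen at C11 followed by C7–H reductive elimination releases dienol 23, which tautomerises to the C11 ketone. The closest known reaction type is the ruthenium-catalysed Alder-ene-type alkene–alkyne coupling, which is established between separate molecules for silylalkynes and for allylic alcohols (redox variant giving γ,δ-unsaturated ketones) and in macrocyclic ring closures. The only ring closed is the fourteen-membered carbocycle C1–C14, formed by intramolecular metallacycle formation between the two chain ends under high dilution. No stereocentre is created: the 7,8-geometry (silicon cis to C6, C6 and C9 trans) follows from the cis addition of H and C9 across the alkyne, and the C11 carbinol centre is erased. The step needs regioselectivity for C8 over C7, which the silyl group secures, chemoselectivity for the one monosubstituted alkene over the 1,1-disubstituted and trisubstituted ones, which the steric demand of the metallacycle secures, and ring closure over chain growth, which slow addition secures.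

Step 13
Reactants: 24 (1S,2S,3E,7Z,12Z)-11-oxo-8-(trimethylsilyl)-19-norcembra-3,7,12,15(17)-tetraen-16,2-olide
Product: 25 (1S,2S,3E,7Z,12Z)-8-iodo-11-oxo-19-norcembra-3,7,12,15(17)-tetraen-16,2-olide
Conditions: NIS, (CF3)2CHOH, 0 °C
Reagents that add atoms: N-iodosuccinimide, O=C1CCC(=O)N1I
Why: Ipso-iododesilylation of the vinylsilane proceeds through the β-silyl cation with retention of alkene geometry, and the other alkenes are conjugated or allylically deactivated and should not compete.

Step 14
Reactants: 25 (1S,2S,3E,7Z,12Z)-8-iodo-11-oxo-19-norcembra-3,7,12,15(17)-tetraen-16,2-olide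
Product: 26 (1S,2S,3E,7E,12Z)-11-oxocembra-3,7,12,15(17)-tetraen-16,2-olide
Conditions: MeZnCl, Pd(PPh3)4 (5 mol%), THF, rt
Reagents that add atoms: methylzinc chloride, C[Zn]Cl
Why: Negishi coupling on zerovalent palladium replaces iodine by methyl with retention to give the 7E-trisubstituted alkene, and the organozinc halide does not add to the ketone, the enone or the α-methylene lactone.

Step 15
Reactants: 26 (1S,2S,3E,7E,12Z)-11-oxocembra-3,7,12,15(17)-tetraen-16,2-olide
Product: 27 (1S,2S,7S,8S,3E,12Z)-7,8-epoxy-11-oxocembra-3,12,15(17)-trien-16,2-olide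
Conditions: L-fructose-derived Shi ketone (30 mol%), Oxone (2KHSO5·KHSO4·K2SO4), K2CO3, Bu4NHSO4, MeCN–(MeO)2CH2–aqueous buffer (pH 10.5), 0 °C
Reagents that add atoms: potassium peroxymonosulfate (active part of Oxone), [K+].[O-]S(=O)(=O)OO
Why: In this Shi epoxidation the chiral dioxirane should attack the only electron-rich trisubstituted alkene (3,4 is deactivated by the allylic lactone oxygen, 12,13 and 15,17 are conjugated to carbonyl groups), the ketone enantiomer is chosen to give the (7S,8S)-epoxide, and the E geometry becomes the trans relationship of C6 and C9.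

Step 16
Reactants: 27 (1S,2S,7S,8S,3E,12Z)-7,8-epoxy-11-oxocembra-3,12,15(17)-trien-16,2-olide
Product: 29 (1S,2S,7S,8R,3E,12Z)-8,11-epidioxy-7,11-dihydroxycembra-3,12,15(17)-trien-16,2-olide, via perhydrate 28 (not isolated)
Conditions: H2O2 (anhydrous, Et2O), H3PMo12O40 (5 mol%), 0 °C → rt
Reagents that add atoms: hydrogen peroxide, OO
Why: The ketone adds H2O2 to give hydroperoxy-hemiketal 28, whose terminal peroxide oxygen should open the acid-activated epoxide at the tertiary carbon C8 in a 6-exo mode with inversion (epoxide perhydrolysis), which sets C8 (R) anti to the C7 hydroxyl and closes the 1,2-dioxane ring.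

Step 17
Reactants: 29 (1S,2S,7S,8R,3E,12Z)-8,11-epidioxy-7,11-dihydroxycembra-3,12,15(17)-trien-16,2-olide
Product: 30 (1S,2S,7S,8R,11S,3E,12Z)-8,11-epidioxy-7-hydroxycembra-3,12,15(17)-trien-16,2-olide (7-deacetyldenticulatolide)
Conditions: Et3SiH, BF3·OEt2, CH2Cl2, −78 °C
Reagents that add atoms: none
Why: Ionisation of the peroxy-hemiketal to the cyclic, allyl-stabilised peroxycarbenium ion and hydride transfer from the silane (ionic reduction of a peroxyketal) should give C11–H, with hydride entering on the C8-methyl face of the dioxane ring that the macrocyclic bridge does not cover, which gives 11S with C7 and C12 cis on the dioxane.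

Step 18
Reactants: 30 7-deacetyldenticulatolide
Product: 31 denticulatolide
Conditions: Ac2O, pyridine, DMAP (cat.), CH2Cl2, 0 °C
Reagents that add atoms: acetic anhydride, CC(=O)OC(C)=O
Why: Acetylation of the secondary C7 alcohol under nucleophilic catalysis, mild enough for the peroxide and the α-methylene lactone.

**Compound list**
1 | hexa-1,5-diyne | C#CCCC#C | starting material
2 | lithium hexa-1,5-diyn-1-ide | [Li]C#CCCC#C | intermediate
3 | trimethyl(hexa-1,5-diyn-1-yl)silane | C[Si](C)(C)C#CCCC#C | intermediate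
4 | dimethyl[(1E)-2-methyl-6-(trimethylsilyl)hex-1-en-5-yn-1-yl]alumane | C[Al](C)/C=C(\C)CCC#C[Si](C)(C)C | intermediate
5 | lithium butyl(dimethyl)[(1E)-2-methyl-6-(trimethylsilyl)hex-1-en-5-yn-1-yl]aluminate | [Li+].CCCC[Al-](C)(C)/C=C(\C)CCC#C[Si](C)(C)C | intermediate
6 | (2E)-3-methyl-7-(trimethylsilyl)hept-2-en-6-yn-1-ol | OC/C=C(\C)CCC#C[Si](C)(C)C | intermediate
7 | (2E)-3-methyl-7-(trimethylsilyl)hept-2-en-6-ynal | O=C/C=C(\C)CCC#C[Si](C)(C)C | intermediate
8 | but-3-en-1-ol | C=CCCO | starting material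
9 | methacryloyl chloride | CC(=C)C(=O)Cl | starting material
10 | but-3-en-1-yl 2-methylprop-2-enoate | C=CCCOC(=O)C(C)=C | intermediate
11 | 3-methyl-5,6-dihydro-2H-pyran-2-one | CC1=CCCOC1=O | intermediate
12 | 3-methyl-5,6-dihydro-2H-pyran-2-ol (lactol, present as its aluminium alkoxide) | CC1=CCCOC1O | intermediate
13 | (3Z)-4-methylhepta-3,6-diene-1,5-diol (racemic) | OCC/C=C(C)\C(O)C=C | intermediate
14 | (3Z)-4-methyl-1,5-bis(triethylsilyloxy)hepta-3,6-diene | CC[Si](CC)(CC)OCC/C=C(C)\C(O[Si](CC)(CC)CC)C=C | intermediate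
15 | (3Z)-4-methyl-5-(triethylsilyloxy)hepta-3,6-dienal | O=CC/C=C(C)\C(O[Si](CC)(CC)CC)C=C | intermediate
16 | methyl prop-2-ynoate | C#CC(=O)OC | starting material
17 | methyl 2-(diisobutylalumanyl)prop-2-enoate | C=C([Al](CC(C)C)CC(C)C)C(=O)OC | intermediate
18 | methyl (5Z)-3-hydroxy-6-methyl-2-methylidene-7-(triethylsilyloxy)nona-5,8-dienoate (diastereomer mixture) | C=C(C(=O)OC)C(O)C/C=C(C)\C(O[Si](CC)(CC)CC)C=C | intermediate
19 | methyl (2Z,5Z)-2-(bromomethyl)-6-methyl-7-(triethylsilyloxy)nona-2,5,8-trienoate | COC(=O)/C(CBr)=C/C/C=C(C)\C(O[Si](CC)(CC)CC)C=C | intermediate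
20 | methyl (3S,5Z)-6-methyl-2-methylidene-3-[(1S,2E)-3-methyl-7-(trimethylsilyl)-1-(trimethylsilyloxy)hept-2-en-6-yn-1-yl]-7-(triethylsilyloxy)nona-5,8-dienoate | C=C(C(=O)OC)[C@H](C/C=C(C)\C(O[Si](CC)(CC)CC)C=C)[C@@H](O[Si](C)(C)C)/C=C(\C)CCC#C[Si](C)(C)C | intermediate
21 | methyl (3S,5Z)-7-hydroxy-3-[(1S,2E)-1-hydroxy-3-methyl-7-(trimethylsilyl)hept-2-en-6-yn-1-yl]-6-methyl-2-methylidenenona-5,8-dienoate | C=C(C(=O)OC)[C@H](C/C=C(C)\C(O)C=C)[C@@H](O)/C=C(\C)CCC#C[Si](C)(C)C | intermediate
22 | (4S,5S)-4-[(2Z)-4-hydroxy-3-methylhexa-2,5-dien-1-yl]-3-methylidene-5-[(1E)-2-methyl-6-(trimethylsilyl)hex-1-en-5-yn-1-yl]oxolan-2-one (C11 epimer mixture) | C=C1C(=O)O[C@@H](/C=C(\C)CCC#C[Si](C)(C)C)[C@H]1C/C=C(C)\C(O)C=C | intermediate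
23 | C10=C11 dienol tautomer of 24 (11-hydroxy, 10,11-ene) | C=C1C(=O)O[C@H]2/C=C(\C)CC/C=C(\[Si](C)(C)C)CC=C(O)/C(C)=C\C[C@@H]12 | intermediate
24 | (1S,2S,3E,7Z,12Z)-11-oxo-8-(trimethylsilyl)-19-norcembra-3,7,12,15(17)-tetraen-16,2-olide (silicon cis to C6) | C=C1C(=O)O[C@H]2/C=C(\C)CC/C=C(\[Si](C)(C)C)CCC(=O)/C(C)=C\C[C@@H]12 | intermediate
25 | (1S,2S,3E,7Z,12Z)-8-iodo-11-oxo-19-norcembra-3,7,12,15(17)-tetraen-16,2-olide | C=C1C(=O)O[C@H]2/C=C(\C)CC/C=C(\I)CCC(=O)/C(C)=C\C[C@@H]12 | intermediate
26 | (1S,2S,3E,7E,12Z)-11-oxocembra-3,7,12,15(17)-tetraen-16,2-olide | C=C1C(=O)O[C@H]2/C=C(\C)CC/C=C(\C)CCC(=O)/C(C)=C\C[C@@H]12 | intermediate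
27 | (1S,2S,7S,8S,3E,12Z)-7,8-epoxy-11-oxocembra-3,12,15(17)-trien-16,2-olide | C=C1C(=O)O[C@H]2/C=C(\C)CC[C@@H]3O[C@@]3(C)CCC(=O)/C(C)=C\C[C@@H]12 | intermediate
28 | (1S,2S,7S,8S,3E,12Z)-7,8-epoxy-11-hydroperoxy-11-hydroxycembra-3,12,15(17)-trien-16,2-olide (perhydrate) | C=C1C(=O)O[C@H]2/C=C(\C)CC[C@@H]3O[C@@]3(C)CCC(O)(OO)/C(C)=C\C[C@@H]12 | intermediate
29 | (1S,2S,7S,8R,3E,12Z)-8,11-epidioxy-7,11-dihydroxycembra-3,12,15(17)-trien-16,2-olide (C11 hemiketal epimers) | C=C1C(=O)O[C@H]2/C=C(\C)CC[C@H](O)[C@@]3(C)CCC(O)(OO3)/C(C)=C\C[C@@H]12 | intermediate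
30 | (1S,2S,7S,8R,11S,3E,12Z)-8,11-epidioxy-7-hydroxycembra-3,12,15(17)-trien-16,2-olide | C=C1C(=O)O[C@H]2/C=C(\C)CC[C@H](O)[C@@]3(C)CC[C@H](OO3)/C(C)=C\C[C@@H]12 | intermediate
31 | denticulatolide, (1S,2S,7S,8R,11S,3E,12Z)-7-acetoxy-8,11-epidioxycembra-3,12,15(17)-trien-16,2-olide | C=C1C(=O)O[C@H]2/C=C(\C)CC[C@H](OC(C)=O)[C@@]3(C)CC[C@H](OO3)/C(C)=C\C[C@@H]12 | target

**Total steps:** 18. **Longest linear sequence:** 15 steps (8 → 31, steps 4–18); fragment A takes 3 steps (1 → 7).

**Steps most likely to fail**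

1. Step 12. What may go wrong: chain growth between two molecules instead of ring closure, ionisation or redox isomerisation of the doubly allylic C11 carbinol at the cationic ruthenium centre, and drift of the 12Z enone geometry once the ketone has formed. Fallback (the ruthenium coupling is run between two molecules and the ring is closed at C1–C2 instead): setting out from 18 and 7, HF·pyridine removes the silyl ether of 18 to give methyl (5Z)-3,7-dihydroxy-6-methyl-2-methylidenenona-5,8-dienoate F1. [CpRu(MeCN)3]PF6 then couples F1, whose only competent alkene is the monosubstituted one, with 7 to give the open-chain keto vinylsilane enal F2. Corey–Kim bromination gives the allylic bromide F3. Intramolecular allylation of the enal with stoichiometric CrCl2 and the same chiral ligand under high dilution closes the fourteen-membered ring as the macrocyclic hydroxy ester F4, which lactonises on mild acid treatment and rejoins the route at 24.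

2. Step 16. What may go wrong: the C11 carbonyl oxygen, or the hydroxyl of the perhydrate, opens the activated epoxide in the 5-exo mode faster than the hydroperoxide does in the 6-exo mode, which leads to a tetrahydrofuran ketal instead of the dioxane. Fallback (peroxide tether first, epoxide second): setting out from 26, H2O2 with catalytic I2 in MeCN converts the ketone into the 11,11-dihydroperoxide F5, which has no hydroxyl or carbonyl oxygen left at C11. Shi epoxidation with the same ketone under the lower-pH protocol gives the (7S,8S)-epoxide F6, which is opened in the same flask by one hydroperoxy group to the 11-hydroperoxy-1,2-dioxane F7. The conditions of step 17 reduce F7 with loss of the hydroperoxy group, and the route is rejoined at 30.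

3. Step 11. What may go wrong: incomplete face selectivity at the enal, or erosion of syn selectivity through equilibration of the γ-substituted allylchromium. Fallback (boron reagent with a closed transition state): setting out from 18 and 7, acetylation (Ac2O, pyridine) gives the acetate F8. Copper-catalysed SN2′ borylation (B2pin2, CuCl, KOtBu) gives the (Z)-allylboronate F9. Allylboration of 7 catalysed by a chiral BINOL-derived phosphoric acid passes through a chair transition state that transcribes the boronate geometry into the syn hydroxy ester F10. PPTS in MeOH removes the silyl ether to give 21, which lactonises to 22.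

**Further compounds**
F1 | step 12 | methyl (5Z)-3,7-dihydroxy-6-methyl-2-methylidenenona-5,8-dienoate | C=C(C(=O)OC)C(O)C/C=C(C)\C(O)C=C
F2 | step 12 | methyl (5Z,10Z,14E)-3-hydroxy-6,14-dimethyl-2-methylidene-7,16-dioxo-10-(trimethylsilyl)hexadeca-5,10,14-trienoate | C=C(C(=O)OC)C(O)C/C=C(C)\C(=O)CC/C(=C/CC/C(C)=C/C=O)[Si](C)(C)C
F3 | step 12 | methyl (2Z,5Z,10Z,14E)-2-(bromomethyl)-6,14-dimethyl-7,16-dioxo-10-(trimethylsilyl)hexadeca-2,5,10,14-tetraenoate | COC(=O)/C(CBr)=C/C/C=C(C)\C(=O)CC/C(=C/CC/C(C)=C/C=O)[Si](C)(C)C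
F4 | step 12 | methyl 2-[(1S,2S,3E,7Z,12Z)-2-hydroxy-4,12-dimethyl-11-oxo-8-(trimethylsilyl)cyclotetradeca-3,7,12-trien-1-yl]prop-2-enoate | C=C(C(=O)OC)[C@@H]1C/C=C(C)\C(=O)CC/C(=C/CC/C(C)=C/[C@@H]1O)[Si](C)(C)C
F5 | step 16 | (1S,2S,3E,7E,12Z)-11,11-dihydroperoxycembra-3,7,12,15(17)-tetraen-16,2-olide | C=C1C(=O)O[C@H]2/C=C(\C)CC/C=C(\C)CCC(OO)(OO)/C(C)=C\C[C@@H]12
F6 | step 16 | (1S,2S,7S,8S,3E,12Z)-7,8-epoxy-11,11-dihydroperoxycembra-3,12,15(17)-trien-16,2-olide | C=C1C(=O)O[C@H]2/C=C(\C)CC[C@@H]3O[C@@]3(C)CCC(OO)(OO)/C(C)=C\C[C@@H]12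
F7 | step 16 | (1S,2S,7S,8R,3E,12Z)-8,11-epidioxy-11-hydroperoxy-7-hydroxycembra-3,12,15(17)-trien-16,2-olide | C=C1C(=O)O[C@H]2/C=C(\C)CC[C@H](O)[C@@]3(C)CCC(OO)(OO3)/C(C)=C\C[C@@H]12
F8 | step 11 | methyl (5Z)-3-acetoxy-6-methyl-2-methylidene-7-(triethylsilyloxy)nona-5,8-dienoate | C=C(C(=O)OC)C(OC(C)=O)C/C=C(C)\C(O[Si](CC)(CC)CC)C=C
F9 | step 11 | methyl (2E,5Z)-6-methyl-2-[(4,4,5,5-tetramethyl-1,3,2-dioxaborolan-2-yl)methyl]-7-(triethylsilyloxy)nona-2,5,8-trienoate | COC(=O)/C(CB1OC(C)(C)C(C)(C)O1)=C/C/C=C(C)\C(O[Si](CC)(CC)CC)C=C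
F10 | step 11 | methyl (3S,5Z)-3-[(1S,2E)-1-hydroxy-3-methyl-7-(trimethylsilyl)hept-2-en-6-yn-1-yl]-6-methyl-2-methylidene-7-(triethylsilyloxy)nona-5,8-dienoate | C=C(C(=O)OC)[C@H](C/C=C(C)\C(O[Si](CC)(CC)CC)C=C)[C@@H](O)/C=C(\C)CCC#C[Si](C)(C)C
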